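**Retrosynthetic overview**
- The target comes from a Z-cyclodecenol lactone by C1 desilylation, C3 oxidation and C4=C5 epoxidation. The ten-membered ring is closed at C3–C4 by Nozaki–Hiyama–Kishi coupling of a Z-vinyl iodide with an aldehyde.
- The α-methylene-γ-lactone is closed before the carbocycle, by attack of O6 on the C12 methyl ester once O8 carries the tiglate.
- The key disconnection is C7–C8. An intermolecular indium Barbier allylation joins the east aldehyde (C8–C10, C1–C3) to the west Z-2-(bromomethyl)enoate (C4–C7, C11–C13) and creates C7, C8 and the C11=C13 methylene.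
- The west bromide comes from (R)-solketal, which supplies C6, by Stork–Zhao Z-iodo-olefination, vinylalumination and SN2′ bromination. The east aldehyde comes from propane-1,3-diol by Brown anti-crotylation (C1, C10) and hydroboration.
- Ring order: γ-lactone, then ten-membered carbocycle, then oxirane.

Assumption: locants C1–C15 follow germacrane numbering of the target (C1 carbinol, C3 ketone, C4–C5 oxirane, O6 lactone oxygen, O8 tiglate, C10 methyl-bearing carbon, C11=C13 methylene, C12 lactone carbonyl). The C3 carbinol from step 19 is carried as whatever epimer mixture forms, because step 21 removes it.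

**West bromide (steps 1–8)**

Step 1
Reactants: 1 (R)-solketal
Product: 2 (S)-glyceraldehyde acetonide
Conditions: TEMPO (cat.), PhI(OAc)2, CH2Cl2, rt; used crude at once
Reagents that add atoms: none
Why: The TEMPO (oxoammonium) oxidation stops at the aldehyde under near-neutral conditions, so the acetonide and the α-stereocentre (future C6) survive.

Step 2
Reactants: 2 (S)-glyceraldehyde acetonide
Product: 3 (4R)-4-[(1Z)-2-iodoprop-1-en-1-yl]-2,2-dimethyl-1,3-dioxolane
Conditions: EtPPh3I, n-BuLi, THF, rt; I2, −78 °C; NaN(SiMe3)2, −20 °C; then 2, −78 °C → rt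
Reagents that add atoms: ethyltriphenylphosphonium iodide CC[P+](c1ccccc1)(c1ccccc1)c1ccccc1.[I-]; iodine II
Why: The Stork–Zhao Wittig olefination with the non-stabilised α-iodo ylide is kinetically Z-selective, which puts iodine cis to C6 (the later cis C3/C6 relationship) and leaves C6 untouched.

Step 3
Reactants: 3 Z-iodoalkenyl acetonide
Product: 4 (2R,3Z)-4-iodopent-3-ene-1,2-diol
Conditions: AcOH/H2O (4:1), 40 °C
Reagents that add atoms: none
Why: Acid-catalysed acetal hydrolysis frees the 1,2-diol without affecting the vinyl iodide or the carbinol configuration.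

Step 4
Reactants: 4 iodopentenediol
Product: 5 (4R)-4-[(1Z)-2-iodoprop-1-en-1-yl]-2-(4-methoxyphenyl)-1,3-dioxolane
Conditions: 4-MeOC6H4CH(OMe)2, PPTS (cat.), CH2Cl2, rt
Reagents that add atoms: 4-methoxybenzaldehyde dimethyl acetal COc1ccc(C(OC)OC)cc1
Why: Acid-catalysed transacetalisation gives the five-membered 4-methoxybenzylidene acetal, and its new acetal carbon is an epimer mixture that step 5 removes.

Step 5
Reactants: 5 4-methoxybenzylidene acetal
Product: 6 (2R,3Z)-4-iodo-2-[(4-methoxybenzyl)oxy]pent-3-en-1-ol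
Conditions: i-Bu2AlH, CH2Cl2, −78 → 0 °C
Reagents that add atoms: none
Why: In this regioselective reductive acetal opening aluminium binds the less hindered primary oxygen, so hydride delivery leaves the PMB group on the secondary C6 oxygen and frees the primary alcohol.

Step 6
Reactants: 6 PMB-protected primary alcohol
Product: 7 (2R,3Z)-4-iodo-2-[(4-methoxybenzyl)oxy]pent-3-enal
Conditions: DMP, CH2Cl2, 0 °C → rt; used at once
Reagents that add atoms: none
Why: The Dess–Martin oxidation is fast and non-basic, and allylic 1,3-strain from the cis iodine holds the C6–H bond in the alkene plane, which slows enolisation of this α-alkoxy β,γ-unsaturated aldehyde.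

Step 7
Reactants: 7 α-PMB-oxy aldehyde
Product: 8 methyl (4R,5Z)-3-hydroxy-6-iodo-4-[(4-methoxybenzyl)oxy]-2-methylidenehept-5-enoate
Conditions: i-Bu2AlH, HMPA, THF, 0 °C; methyl propiolate, 0 °C; then 7, 0 °C → rt
Reagents that add atoms: methyl propiolate C#CC(=O)OC
Why: Vinylalumination (hydroalumination of the propiolate, then 1,2-addition of the α-ester vinylalane) gives the Morita–Baylis–Hillman-type adduct without amine base, and the new C7 carbinol centre is a mixture that step 8 removes.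

Step 8
Reactants: 8 Baylis–Hillman-type alcohol
Product: 9 methyl (2Z,4S,5Z)-2-(bromomethyl)-6-iodo-4-[(4-methoxybenzyl)oxy]hepta-2,5-dienoate (west bromide)
Conditions: NBS, Me2S, CH2Cl2, 0 °C; then 8, 0 °C → rt
Reagents that add atoms: N-bromosuccinimide O=C1CCC(=O)N1Br
Why: Corey–Kim-type activation followed by SN2′ attack of bromide at the methylene terminus gives the rearranged primary bromide, and the transition state that keeps the C6 branch away from the ester makes the alkene Z (C6 cis to CH2Br).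

**East aldehyde (steps 9–14)**

Step 9
Reactants: 10 propane-1,3-diol
Product: 11 3-[(4-methoxybenzyl)oxy]propan-1-ol
Conditions: NaH, PMBCl, Bu4NI (cat.), THF, 0 °C → rt (diol in excess)
Reagents that add atoms: 4-methoxybenzyl chloride COc1ccc(CCl)cc1
Why: Williamson etherification with the symmetrical diol in excess gives the mono-ether cleanly.

Step 10
Reactants: 11 mono-PMB ether
Product: 12 3-[(4-methoxybenzyl)oxy]propanal
Conditions: TEMPO (cat.), PhI(OAc)2, CH2Cl2, rt
Reagents that add atoms: none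
Why: The TEMPO oxidation of the primary alcohol stops at the aldehyde and leaves the PMB ether intact.

Step 11
Reactants: 12 3-(PMB-oxy)propanal
Product: 14 (3R,4S)-1-[(4-methoxybenzyl)oxy]-4-methylhex-5-en-3-ol, via diisopinocampheylborinate 13 (not isolated)
Conditions: freshly prepared (E)-crotyl-B(Ipc)2 of the (+)-α-pinene series, THF/Et2O, −78 °C; then aq. NaOH, H2O2, 0 °C → rt
Reagents that add atoms: (E)-crotyldiisopinocampheylborane C/C=C/CB([C@@H]1C[C@@H]2C[C@H]([C@H]1C)C2(C)C)[C@@H]1C[C@@H]2C[C@H]([C@H]1C)C2(C)C (its Ipc2B part stays only in 13)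
Why: In the Brown asymmetric crotylboration the E-crotyl group reacts through a closed Zimmerman–Traxler chair to give the anti C1/C10 relationship, and the Ipc ligands direct attack to the Si face, so C1 (R) and C10 (S) are set by reagent control.

Step 12
Reactants: 14 anti homoallylic alcohol
Product: 15 tert-butyl({(3R,4S)-1-[(4-methoxybenzyl)oxy]-4-methylhex-5-en-3-yl}oxy)dimethylsilane
Conditions: TBSOTf, 2,6-lutidine, CH2Cl2, 0 °C
Reagents that add atoms: tert-butyldimethylsilyl triflate CC(C)(C)[Si](C)(C)OS(=O)(=O)C(F)(F)F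
Why: Silylation of the hindered secondary alcohol with the triflate occurs at oxygen only, so C1 keeps its configuration and is masked until the last step.

Step 13
Reactants: 15 TBS ether
Product: 17 (3S,4R)-4-[(tert-butyldimethylsilyl)oxy]-6-[(4-methoxybenzyl)oxy]-3-methylhexan-1-ol, via B-alkyl-9-BBN adduct 16 (not isolated)
Conditions: 9-BBN-H, THF, 0 °C → rt; then aq. NaOH, H2O2
Reagents that add atoms: 9-borabicyclo[3.3.1]nonane C1CC2CCCC(C1)B2 (stays only in 16); hydrogen peroxide OO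
Why: Anti-Markovnikov hydroboration–oxidation of the terminal vinyl group places oxygen on the terminal carbon (C8) and creates no stereocentre.

Step 14
Reactants: 17 primary alcohol
Product: 18 (3S,4R)-4-[(tert-butyldimethylsilyl)oxy]-6-[(4-methoxybenzyl)oxy]-3-methylhexanal (east aldehyde)
Conditions: TEMPO (cat.), PhI(OAc)2, CH2Cl2, rt
Reagents that add atoms: none
Why: The TEMPO oxidation gives the aldehyde without over-oxidation, and the β-stereocentre C10 cannot epimerise.

**Fragment union and endgame (steps 15–22)**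

Step 15
Reactants: 9 west bromide; 18 east aldehyde
Product: 20 methyl (3R,4R,6S,7R)-7-[(tert-butyldimethylsilyl)oxy]-4-hydroxy-3-{(1S,2Z)-3-iodo-1-[(4-methoxybenzyl)oxy]but-2-en-1-yl}-9-[(4-methoxybenzyl)oxy]-6-methyl-2-methylidenenonanoate, via allylindium dibromide 19 (not isolated)
Conditions: In powder, THF, rt, Barbier mode (9 added slowly to 18 and In)
Reagents that add atoms: indium [In] (stays only in 19)
Why: In this Barbier-type carbonyl allylation the Z-allylindium attacks through its γ-carbon C7 in a closed transition state where the C6 ether oxygen sits inside and coordinates indium, the iodoalkenyl group points away from the incoming aldehyde and the aldehyde chain lies anti to C11, which gives the 7,8-syn and target 6,7 relationships (C7 R, C8 R), unveils the C11=C13 methylene, and leaves the vinyl iodide, silyl and PMB ethers untouched.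

Step 16
Reactants: 20 homoallylic alcohol
Product: 21 the C8 (chain C4) (2E)-2-methylbut-2-enoate (tiglate) of 20
Conditions: tiglic acid, 2,4,6-Cl3C6H2COCl, Et3N, toluene, rt; then 20, DMAP, 0 °C → rt
Reagents that add atoms: tiglic acid OC(=O)/C(C)=C/C
Why: The Yamaguchi esterification acylates the hindered C8 hydroxyl with retention at C8 and retention of the E alkene, and capping O8 now stops it from lactonising onto C12.

Step 17
Reactants: 21 bis-PMB tiglate
Product: 23 (1R,3S,4R)-4-[(tert-butyldimethylsilyl)oxy]-6-hydroxy-1-{(2S,3R)-2-[(1Z)-2-iodoprop-1-en-1-yl]-4-methylidene-5-oxooxolan-3-yl}-3-methylhexyl (2E)-2-methylbut-2-enoate, via diol ester 22 (not isolated)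
Conditions: DDQ, CH2Cl2/pH 7 buffer, 0 °C; then PPTS (cat.), CH2Cl2, rt
Reagents that add atoms: none
Why: Oxidative PMB cleavage by DDQ frees O6 and O3 together, and acid-catalysed 5-exo lactonisation of the C6 hydroxyl onto the C12 methyl ester then closes the trans α-methylene-γ-butyrolactone without touching any stereocentre.

Step 18
Reactants: 23 hydroxy lactone
Product: 24 (1R,3S,4R)-4-[(tert-butyldimethylsilyl)oxy]-1-{(2S,3R)-2-[(1Z)-2-iodoprop-1-en-1-yl]-4-methylidene-5-oxooxolan-3-yl}-3-methyl-6-oxohexyl (2E)-2-methylbut-2-enoate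
Conditions: DMP, CH2Cl2, 0 °C → rt
Reagents that add atoms: none
Why: The Dess–Martin oxidation converts the only free (primary) alcohol into the C3 aldehyde under non-basic conditions, so the β-silyloxy group is not eliminated.

Step 19
Reactants: 24 iodo aldehyde
Product: 25 (1R,4Z,6R,7R,8R,10S)-1-[(tert-butyldimethylsilyl)oxy]-3-hydroxy-8-(tigloyloxy)germacra-4,11(13)-dien-12,6-olide (C3 epimers)
Conditions: CrCl2 (excess), NiCl2 (cat.), DMSO/THF, 2 mM, slow addition, rt
Reagents that add atoms: none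
Why: In the Nozaki–Hiyama–Kishi coupling the nickel-catalysed alkenylchromium reagent forms with retention of the Z geometry and adds chemoselectively to the aldehyde at high dilution, closing the ten-membered ring at C3–C4 beside the esters and the methylene lactone, and the new C3 centre needs no control because step 21 oxidises it.

Step 20
Reactants: 25 macrocyclic Z-allylic alcohol
Product: 26 (1R,4S,5R,6S,7R,8R,10S)-1-[(tert-butyldimethylsilyl)oxy]-4,5-epoxy-3-hydroxy-8-(tigloyloxy)germacr-11(13)-en-12,6-olide (C3 epimers)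
Conditions: DMDO, acetone/CH2Cl2, −20 → 0 °C
Reagents that add atoms: dimethyldioxirane CC1(C)OO1
Why: Electrophilic epoxidation picks the only electron-rich alkene and attacks the outer face of the Z-cyclodecene, anti to the C6–C7 and C3–C2 ring bonds with H6 held in the alkene plane by allylic 1,3-strain, which places the oxirane oxygen syn to O6 (C4 and C5 as in the target), while the syn addition keeps C3 and C6 cis.

Step 21
Reactants: 26 epoxy alcohol
Product: 27 (1R,4R,5R,6S,7R,8R,10S)-1-[(tert-butyldimethylsilyl)oxy]-4,5-epoxy-3-oxo-8-(tigloyloxy)germacr-11(13)-en-12,6-olide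
Conditions: DMP, CH2Cl2, rt
Reagents that add atoms: none
Why: The Dess–Martin oxidation converts both C3 epimers into the single α,β-epoxy ketone without opening the oxirane or epimerising the quaternary C4.

Step 22
Reactants: 27 TBS-protected epoxy ketone
Product: 28 target
Conditions: HF·pyridine, pyridine, THF, 0 °C → rt
Reagents that add atoms: none
Why: Fluoride-driven desilylation under mildly acidic conditions frees the C1 hydroxyl with retention and avoids the retro-aldol, β-elimination and conjugate addition that basic fluoride would risk.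

**Compound list**
1 | (R)-solketal, [(4R)-2,2-dimethyl-1,3-dioxolan-4-yl]methanol | OC[C@@H]1COC(C)(C)O1 | starting material
2 | (S)-glyceraldehyde acetonide, (4S)-2,2-dimethyl-1,3-dioxolane-4-carbaldehyde | O=C[C@@H]1COC(C)(C)O1 | intermediate
3 | (4R)-4-[(1Z)-2-iodoprop-1-en-1-yl]-2,2-dimethyl-1,3-dioxolane | C/C(I)=C/[C@@H]1COC(C)(C)O1 | intermediate
4 | (2R,3Z)-4-iodopent-3-ene-1,2-diol | C/C(I)=C/[C@@H](O)CO | intermediate
5 | (4R)-4-[(1Z)-2-iodoprop-1-en-1-yl]-2-(4-methoxyphenyl)-1,3-dioxolane (both acetal epimers) | C/C(I)=C/[C@@H]1COC(c2ccc(OC)cc2)O1 | intermediate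
6 | (2R,3Z)-4-iodo-2-[(4-methoxybenzyl)oxy]pent-3-en-1-ol | C/C(I)=C/[C@@H](OCc1ccc(OC)cc1)CO | intermediate
7 | (2R,3Z)-4-iodo-2-[(4-methoxybenzyl)oxy]pent-3-enal | C/C(I)=C/[C@@H](OCc1ccc(OC)cc1)C=O | intermediate
8 | methyl (4R,5Z)-3-hydroxy-6-iodo-4-[(4-methoxybenzyl)oxy]-2-methylidenehept-5-enoate (both C3 epimers) | C/C(I)=C/[C@@H](OCc1ccc(OC)cc1)C(O)C(=C)C(=O)OC | intermediate
9 | west bromide, methyl (2Z,4S,5Z)-2-(bromomethyl)-6-iodo-4-[(4-methoxybenzyl)oxy]hepta-2,5-dienoate | C/C(I)=C/[C@@H](OCc1ccc(OC)cc1)/C=C(\CBr)C(=O)OC | intermediate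
10 | propane-1,3-diol | OCCCO | starting material
11 | 3-[(4-methoxybenzyl)oxy]propan-1-ol | OCCCOCc1ccc(OC)cc1 | intermediate
12 | 3-[(4-methoxybenzyl)oxy]propanal | O=CCCOCc1ccc(OC)cc1 | intermediate
13 | diisopinocampheylborinate of 14 (not isolated) | C=C[C@H](C)[C@H](OB([C@@H]1C[C@@H]2C[C@H]([C@H]1C)C2(C)C)[C@@H]1C[C@@H]2C[C@H]([C@H]1C)C2(C)C)CCOCc1ccc(OC)cc1 | intermediate
14 | (3R,4S)-1-[(4-methoxybenzyl)oxy]-4-methylhex-5-en-3-ol | C=C[C@H](C)[C@H](O)CCOCc1ccc(OC)cc1 | intermediate
15 | tert-butyl({(3R,4S)-1-[(4-methoxybenzyl)oxy]-4-methylhex-5-en-3-yl}oxy)dimethylsilane | C=C[C@H](C)[C@H](O[Si](C)(C)C(C)(C)C)CCOCc1ccc(OC)cc1 | intermediate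
16 | B-alkyl-9-BBN adduct of 15, boron on the terminal carbon (not isolated) | C1CC2CCCC(C1)B2CC[C@H](C)[C@H](O[Si](C)(C)C(C)(C)C)CCOCc1ccc(OC)cc1 | intermediate
17 | (3S,4R)-4-[(tert-butyldimethylsilyl)oxy]-6-[(4-methoxybenzyl)oxy]-3-methylhexan-1-ol | OCC[C@H](C)[C@H](O[Si](C)(C)C(C)(C)C)CCOCc1ccc(OC)cc1 | intermediate
18 | east aldehyde, (3S,4R)-4-[(tert-butyldimethylsilyl)oxy]-6-[(4-methoxybenzyl)oxy]-3-methylhexanal | O=CC[C@H](C)[C@H](O[Si](C)(C)C(C)(C)C)CCOCc1ccc(OC)cc1 | intermediate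
19 | allylindium dibromide from 9, drawn for the allylindium bromide mixture, (2Z,4S,5Z) (not isolated) | C/C(I)=C/[C@@H](OCc1ccc(OC)cc1)/C=C(\C[In](Br)Br)C(=O)OC | intermediate
20 | methyl (3R,4R,6S,7R)-7-[(tert-butyldimethylsilyl)oxy]-4-hydroxy-3-{(1S,2Z)-3-iodo-1-[(4-methoxybenzyl)oxy]but-2-en-1-yl}-9-[(4-methoxybenzyl)oxy]-6-methyl-2-methylidenenonanoate | COC(=O)C(=C)[C@@H]([C@H](OCc1ccc(OC)cc1)/C=C(/C)I)[C@H](O)C[C@H](C)[C@H](O[Si](C)(C)C(C)(C)C)CCOCc1ccc(OC)cc1 | intermediate
21 | methyl (3R,4R,6S,7R)-7-[(tert-butyldimethylsilyl)oxy]-3-{(1S,2Z)-3-iodo-1-[(4-methoxybenzyl)oxy]but-2-en-1-yl}-9-[(4-methoxybenzyl)oxy]-6-methyl-4-{[(2E)-2-methylbut-2-enoyl]oxy}-2-methylidenenonanoate | COC(=O)C(=C)[C@@H]([C@H](OCc1ccc(OC)cc1)/C=C(/C)I)[C@H](OC(=O)/C(C)=C/C)C[C@H](C)[C@H](O[Si](C)(C)C(C)(C)C)CCOCc1ccc(OC)cc1 | intermediate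
22 | diol ester, methyl (3S,4R,6S,7R)-7-[(tert-butyldimethylsilyl)oxy]-9-hydroxy-3-[(1S,2Z)-1-hydroxy-3-iodobut-2-en-1-yl]-6-methyl-4-{[(2E)-2-methylbut-2-enoyl]oxy}-2-methylidenenonanoate (not isolated; same spatial arrangement as 21) | COC(=O)C(=C)[C@@H]([C@H](O)/C=C(/C)I)[C@H](OC(=O)/C(C)=C/C)C[C@H](C)[C@H](O[Si](C)(C)C(C)(C)C)CCO | intermediate
23 | (1R,3S,4R)-4-[(tert-butyldimethylsilyl)oxy]-6-hydroxy-1-{(2S,3R)-2-[(1Z)-2-iodoprop-1-en-1-yl]-4-methylidene-5-oxooxolan-3-yl}-3-methylhexyl (2E)-2-methylbut-2-enoate | C=C1C(=O)O[C@H](/C=C(/C)I)[C@H]1[C@H](OC(=O)/C(C)=C/C)C[C@H](C)[C@H](O[Si](C)(C)C(C)(C)C)CCO | intermediate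
24 | (1R,3S,4R)-4-[(tert-butyldimethylsilyl)oxy]-1-{(2S,3R)-2-[(1Z)-2-iodoprop-1-en-1-yl]-4-methylidene-5-oxooxolan-3-yl}-3-methyl-6-oxohexyl (2E)-2-methylbut-2-enoate | C=C1C(=O)O[C@H](/C=C(/C)I)[C@H]1[C@H](OC(=O)/C(C)=C/C)C[C@H](C)[C@H](O[Si](C)(C)C(C)(C)C)CC=O | intermediate
25 | (1R,4Z,6R,7R,8R,10S)-1-[(tert-butyldimethylsilyl)oxy]-3-hydroxy-8-(tigloyloxy)germacra-4,11(13)-dien-12,6-olide (C3 epimers) | C=C1C(=O)O[C@H]2[C@H]1[C@H](OC(=O)/C(C)=C/C)C[C@H](C)[C@H](O[Si](C)(C)C(C)(C)C)CC(O)/C(C)=C\2 | intermediate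
26 | (1R,4S,5R,6S,7R,8R,10S)-1-[(tert-butyldimethylsilyl)oxy]-4,5-epoxy-3-hydroxy-8-(tigloyloxy)germacr-11(13)-en-12,6-olide (C3 epimers) | C=C1C(=O)O[C@H]2[C@H]1[C@H](OC(=O)/C(C)=C/C)C[C@H](C)[C@H](O[Si](C)(C)C(C)(C)C)CC(O)[C@]1(C)O[C@H]21 | intermediate
27 | (1R,4R,5R,6S,7R,8R,10S)-1-[(tert-butyldimethylsilyl)oxy]-4,5-epoxy-3-oxo-8-(tigloyloxy)germacr-11(13)-en-12,6-olide | C=C1C(=O)O[C@H]2[C@H]1[C@H](OC(=O)/C(C)=C/C)C[C@H](C)[C@H](O[Si](C)(C)C(C)(C)C)CC(=O)[C@]1(C)O[C@H]21 | intermediate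
28 | (1R,4R,5R,6S,7R,8R,10S)-4,5-epoxy-1-hydroxy-3-oxo-8-(tigloyloxy)germacr-11(13)-en-12,6-olide | C=C1C(=O)O[C@H]2[C@H]1[C@H](OC(=O)/C(C)=C/C)C[C@H](C)[C@H](O)CC(=O)[C@]1(C)O[C@H]21 | target

**Totals**
- Total step count: 22.
- Longest linear sequence: 16 steps (steps 1–8, then 15–22).

**Steps most likely to fail**

Step 15 (facial selectivity at C7 and competing 1,4-elimination of the C6 alkoxide).
- Risk: the ether oxygen may not hold indium. The rotamer with H6 inside would then win and give the wrong C6/C7 relationship.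
- Fallback, setting out from 9 (with 18) and coming back at 23:
  - DDQ removes the PMB group of 9 to give the free hydroxy bromide F1.
  - F1 is coupled at once with 18 using indium powder in water/THF. A free hydroxyl binds indium far more firmly than an ether, and the product is the diol ester F2.
  - PPTS equilibrates F2 to the more stable trans 6,12-lactone, the hydroxy lactone F3.
  - Yamaguchi tigloylation of the remaining C8 hydroxyl gives the PMB-protected tiglate F4.
  - DDQ removal of the last PMB ether gives 23.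

Step 19 (ten-membered ring closure; oligomerisation or reduction of the iodide).
- Fallback, setting out from 24 and coming back at 25. It replaces the aldehyde addition by an acylative cross-coupling:
  - Pinnick oxidation (NaClO2, NaH2PO4, 2-methyl-2-butene) gives the carboxylic acid F5.
  - EtSH, EDC and DMAP give the S-ethyl thioester F6.
  - (Me3Sn)2 with Pd(PPh3)4 exchanges iodine for tin with retention to give the vinylstannane F7.
  - A Liebeskind–Srogl-type ring closure (Pd2(dba)3, P(2-furyl)3, copper thiophene-2-carboxylate, high dilution) gives the macrocyclic Z-enone F8.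
  - Luche reduction (NaBH4, CeCl3·7H2O, MeOH, −78 °C) gives 25.

Step 20 (face of epoxidation on the macrocycle).
- Risk: the oxidant may deliver oxygen to the wrong face.
- Fallback, setting out from 25 and coming back at 26. It inverts the facial outcome by a halohydrin sequence:
  - NBS in aqueous acetone forms the bromonium ion on the face the oxidant preferred, and water opens it at the tertiary C4 from the opposite face to give the bromohydrin F9.
  - K2CO3 in acetone closes the C4 alkoxide onto C5 with inversion to give 26.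

Further compounds
F1 | step 15 | free hydroxy bromide, methyl (2Z,4S,5Z)-2-(bromomethyl)-4-hydroxy-6-iodohepta-2,5-dienoate | C/C(I)=C/[C@@H](O)/C=C(\CBr)C(=O)OC
F2 | step 15 | diol ester, methyl (3R,4R,6S,7R)-7-[(tert-butyldimethylsilyl)oxy]-4-hydroxy-3-[(1S,2Z)-1-hydroxy-3-iodobut-2-en-1-yl]-9-[(4-methoxybenzyl)oxy]-6-methyl-2-methylidenenonanoate | COC(=O)C(=C)[C@@H]([C@H](O)/C=C(/C)I)[C@H](O)C[C@H](C)[C@H](O[Si](C)(C)C(C)(C)C)CCOCc1ccc(OC)cc1
F3 | step 15 | hydroxy lactone, (4R,5S)-4-{(1R,3S,4R)-4-[(tert-butyldimethylsilyl)oxy]-1-hydroxy-6-[(4-methoxybenzyl)oxy]-3-methylhexyl}-5-[(1Z)-2-iodoprop-1-en-1-yl]-3-methylideneoxolan-2-one | C=C1C(=O)O[C@H](/C=C(/C)I)[C@H]1[C@H](O)C[C@H](C)[C@H](O[Si](C)(C)C(C)(C)C)CCOCc1ccc(OC)cc1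
F4 | step 15 | PMB-protected tiglate, the 6-O-(4-methoxybenzyl) ether of 23 | C=C1C(=O)O[C@H](/C=C(/C)I)[C@H]1[C@H](OC(=O)/C(C)=C/C)C[C@H](C)[C@H](O[Si](C)(C)C(C)(C)C)CCOCc1ccc(OC)cc1
F5 | step 19 | carboxylic acid, the C3 acid corresponding to aldehyde 24 | C=C1C(=O)O[C@H](/C=C(/C)I)[C@H]1[C@H](OC(=O)/C(C)=C/C)C[C@H](C)[C@H](O[Si](C)(C)C(C)(C)C)CC(=O)O
F6 | step 19 | S-ethyl thioester of F5 | C=C1C(=O)O[C@H](/C=C(/C)I)[C@H]1[C@H](OC(=O)/C(C)=C/C)C[C@H](C)[C@H](O[Si](C)(C)C(C)(C)C)CC(=O)SCC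
F7 | step 19 | vinylstannane, F6 with trimethylstannyl in place of iodine (tin cis to C6) | C=C1C(=O)O[C@H](/C=C(/C)[Sn](C)(C)C)[C@H]1[C@H](OC(=O)/C(C)=C/C)C[C@H](C)[C@H](O[Si](C)(C)C(C)(C)C)CC(=O)SCC
F8 | step 19 | macrocyclic Z-enone, (1R,4Z,6R,7R,8R,10S)-1-[(tert-butyldimethylsilyl)oxy]-3-oxo-8-(tigloyloxy)germacra-4,11(13)-dien-12,6-olide | C=C1C(=O)O[C@H]2[C@H]1[C@H](OC(=O)/C(C)=C/C)C[C@H](C)[C@H](O[Si](C)(C)C(C)(C)C)CC(=O)/C(C)=C\2
F9 | step 20 | bromohydrin, (1R,4S,5S,6S,7R,8R,10S)-5-bromo-1-[(tert-butyldimethylsilyl)oxy]-3,4-dihydroxy-8-(tigloyloxy)germacr-11(13)-en-12,6-olide (C3 epimers) | C=C1C(=O)O[C@H]2[C@H]1[C@H](OC(=O)/C(C)=C/C)C[C@H](C)[C@H](O[Si](C)(C)C(C)(C)C)CC(O)[C@](C)(O)[C@H]2Br
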